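**Retrosynthetic overview**

1. Malabaricone C is traced back to a derivative with two O-methyl groups on ring A (the 2,6-dioxygenated ring) and two O-acetyl groups on ring B (the catechol ring); one flask unmasks all four phenols.
2. Key disconnection: the bond between the benzylic carbon C9 and ring B. It is formed together with the C1 ketone by a photoredox/nickel ring-opening arylation of 1-(2,6-dimethoxyphenyl)cyclononan-1-ol with 4-bromo-1,2-phenylene diacetate.
3. Enabling feature: the ketone carbon C1 and the benzylic carbon C9 are the two ends of an unbranched nine-carbon chain, and C1 carries the electron-rich ring A. Tying C9 back to C1 gives a symmetric tertiary cyclononanol whose alkoxy radical, generated through ring A as redox antenna, cleaves the C1–C9 bond to the aryl ketone and a primary C9 radical.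
4. The cyclononanol comes from C2-lithiated 1,3-dimethoxybenzene and cyclononanone; the aryl bromide comes from 4-bromocatechol.
5. No ring is formed in the route: rings A and B are bought as benzenes, and the temporary nine-membered carbocycle is bought as cyclononanone and opened in the key step.

Key step: step 3

Remarks: the target has no stereocentre. C1 is the ketone carbon and C9 the benzylic carbon of the nonanone chain. Cyclononanone, 1,3-dimethoxybenzene and 4-bromocatechol are assumed to be purchased. Abbreviations: dF(CF3)ppy = cyclometalated 2-(2,4-difluorophenyl)-5-(trifluoromethyl)pyridine; 5,5'-d(CF3)bpy = 5,5'-bis(trifluoromethyl)-2,2'-bipyridine; dtbbpy = 4,4'-di-tert-butyl-2,2'-bipyridine; dme = 1,2-dimethoxyethane.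

**Route**

Step 1
Reactants: 1 1,3-dimethoxybenzene; 2 cyclononanone
Product: 5 1-(2,6-dimethoxyphenyl)cyclononan-1-ol, via 2,6-dimethoxyphenyllithium 3 (not isolated), via (2,6-dimethoxyphenyl)cerium dichloride 4 (not isolated)
Conditions: n-BuLi, THF, 0 °C to rt; anhydrous CeCl3, THF, −78 °C; then 2, −78 to 0 °C; sat. aq. NH4Cl
Reagents that add atoms: none
Why: Directed ortho-lithiation of 1 takes place at C2 between the two methoxy groups, and transmetalation to the weakly basic, oxophilic organocerium reagent (Imamoto-type organocerium addition) should favour 1,2-addition over enolisation of the sluggish medium-ring ketone; the carbinol carbon is no stereocentre because the two ring arms are identical.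

Step 2
Reactants: 6 4-bromobenzene-1,2-diol (4-bromocatechol)
Product: 7 4-bromo-1,2-phenylene diacetate
Conditions: Ac2O, pyridine, DMAP (cat.), CH2Cl2, 0 °C to rt
Reagents that add atoms: acetic anhydride, CC(=O)OC(C)=O
Why: DMAP-catalysed O-acetylation of both phenols (nucleophilic acyl substitution) should be clean, and the acetyl groups make ring B electron-poor, so that it is inert to the photo-oxidant of step 3 and leaves with methanol in step 4.

Step 3
Reactants: 5 1-(2,6-dimethoxyphenyl)cyclononan-1-ol; 7 4-bromo-1,2-phenylene diacetate
Product: 8 4-[9-(2,6-dimethoxyphenyl)-9-oxononyl]-1,2-phenylene diacetate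
Conditions: [Ir(dF(CF3)ppy)2(5,5'-d(CF3)bpy)]PF6 (2 mol%), NiBr2(dme) (10 mol%), dtbbpy (15 mol%), 2,4,6-collidine (2 equiv), MeCN/PhCF3 (1:1), blue LEDs (450 nm), rt, argon
Reagents that add atoms: none
Why: The photoexcited iridium complex should oxidise ring A of 5, the only electron-rich arene in the flask because ring B is an electron-poor diacetate, to its radical cation; collidine-assisted proton-coupled electron transfer then gives the tertiary alkoxy radical, and β-scission of the C1–C9 ring bond, driven by release of the strain of the nine-membered ring, delivers the aryl ketone and a primary radical at C9. This radical is captured by the aryl(bromo) divalent nickel complex formed from 7, reductive elimination from trivalent nickel forms the C9–aryl bond, the reduced (divalent) iridium returns the electron to nickel and collidine takes up the HBr, so the step is redox-neutral. The closest known reaction type is the proton-coupled-electron-transfer ring opening of 1-(methoxyaryl)cycloalkanols merged with nickel-catalysed arylation of the distal alkyl radical by aryl bromides. No ring is closed (one is opened) and no stereocentre is created. The step needs chemoselective one-electron oxidation, secured by the methoxy groups on ring A against the acetoxy groups on ring B and by the fact that ring A becomes an acyl-deactivated arene in 8 and is not oxidised again, and it needs a single site of scission, secured by the symmetry of the cyclononanol (both ring bonds at C1 give the same radical) while re-closure to a nine-membered ring is too slow to compete. Capture of the primary radical by nickel must outrun hydrogen-atom transfer, which the absence of thiols or other good hydrogen donors and a high nickel loading should secure.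

Step 4
Reactants: 8 4-[9-(2,6-dimethoxyphenyl)-9-oxononyl]-1,2-phenylene diacetate
Product: 10 malabaricone C, via bisphenol diacetate 9 (not isolated)
Conditions: BBr3 (6 equiv), CH2Cl2, −78 °C to rt; then MeOH, 0 to 40 °C; degassed aqueous work-up
Reagents that add atoms: none
Why: BBr3 should cleave the two aryl methyl ethers that flank the ketone (Lewis-acid ether cleavage, helped by chelation to the carbonyl oxygen), and the HBr formed when methanol is added transesterifies the two aryl acetates, so that all four phenols are set free in one flask without touching the ketone or the chain.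

**Compound list**

1 | 1,3-dimethoxybenzene | COc1cccc(OC)c1 | starting material
2 | cyclononanone | O=C1CCCCCCCC1 | starting material
3 | 2,6-dimethoxyphenyllithium | [Li]c1c(OC)cccc1OC | intermediate (not isolated)
4 | (2,6-dimethoxyphenyl)cerium dichloride | COc1cccc(OC)c1[Ce](Cl)Cl | intermediate (not isolated)
5 | 1-(2,6-dimethoxyphenyl)cyclononan-1-ol | COc1cccc(OC)c1C2(O)CCCCCCCC2 | intermediate
6 | 4-bromobenzene-1,2-diol (4-bromocatechol) | Oc1ccc(Br)cc1O | starting material
7 | 4-bromo-1,2-phenylene diacetate | CC(=O)Oc1ccc(Br)cc1OC(C)=O | intermediate
8 | 4-[9-(2,6-dimethoxyphenyl)-9-oxononyl]-1,2-phenylene diacetate | COc1cccc(OC)c1C(=O)CCCCCCCCc1ccc(OC(C)=O)c(OC(C)=O)c1 | intermediate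
9 | 4-[9-(2,6-dihydroxyphenyl)-9-oxononyl]-1,2-phenylene diacetate | CC(=O)Oc1ccc(CCCCCCCCC(=O)c2c(O)cccc2O)cc1OC(C)=O | intermediate (not isolated)
10 | malabaricone C, 1-(2,6-dihydroxyphenyl)-9-(3,4-dihydroxyphenyl)nonan-1-one | O=C(CCCCCCCCc1ccc(O)c(O)c1)c1c(O)cccc1O | target

**Summary**

Total step count: 4. Longest linear sequence: 3 steps (steps 1, 3 and 4).

**Steps most likely to fail**

Step 3. The ring opening and the arylation may fail to stay coupled. The cyclononyloxy radical may undergo transannular hydrogen transfer instead of β-scission, the primary radical may pick up a hydrogen atom before nickel intercepts it, or the proton-coupled electron transfer may be slow because the hydroxyl group is hydrogen-bonded to an ortho methoxy group. The fallback gives up the ring-opening logic and sets out from the aryllithium 3. Acylation of 3 with N-methoxy-N-methylnon-8-enamide F1 (made from commercial non-8-enoic acid, 1,1'-carbonyldiimidazole and N,O-dimethylhydroxylamine hydrochloride) should give 1-(2,6-dimethoxyphenyl)non-8-en-1-one F2. Anti-Markovnikov hydroboration of the terminal alkene with 9-BBN-H in THF should give 9-[9-(2,6-dimethoxyphenyl)-9-oxononyl]-9-borabicyclo[3.3.1]nonane F3, used without isolation in a B-alkyl Suzuki–Miyaura coupling with commercial 4-bromo-1,2-dimethoxybenzene (PdCl2(dppf), K3PO4, THF/DMF/H2O, 60 °C). This forms the same benzylic–aryl bond and should give 9-(3,4-dimethoxyphenyl)-1-(2,6-dimethoxyphenyl)nonan-1-one F4. Fourfold demethylation with BBr3 in CH2Cl2 comes back to the route at 10.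

Step 1. Proton transfer (enolisation of the medium-ring ketone) may outrun carbonyl addition of the hindered aryl nucleophile, so that 1 and 2 are returned. The fallback sets out from 2 and makes the enolisation the productive event. KN(SiMe3)2 and PhNTf2 in THF at −78 °C should give cyclonon-1-en-1-yl trifluoromethanesulfonate F5. Suzuki–Miyaura coupling with commercial (2,6-dimethoxyphenyl)boronic acid (Pd(OAc)2, SPhos, K3PO4, toluene/H2O) should give 1-(2,6-dimethoxyphenyl)cyclonon-1-ene F6. Mukaiyama hydration (Co(acac)2, PhSiH3, O2, THF) places the hydroxyl group on the more substituted benzylic carbon through the tertiary radical and comes back to the route at 5.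

Step 4. While the strong Lewis acid is present, an acetyl group may migrate to carbon (Fries-type) or ester cleavage may stay incomplete, and the free catechol may oxidise during prolonged acidic methanolysis. The fallback sets out from 8 and replaces the one-flask unmasking by two orthogonal operations. Aminolysis with pyrrolidine (CH2Cl2, 0 °C, argon) removes both acetyl groups before any Lewis acid is present and should give 9-(3,4-dihydroxyphenyl)-1-(2,6-dimethoxyphenyl)nonan-1-one F7, which is isolated. Chelation-assisted cleavage of the two methoxy groups next to the ketone with BBr3 (CH2Cl2, −78 to 0 °C, aqueous quench) then comes back to the route at 10.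

**Further compounds**

F1 | step 3 | N-methoxy-N-methylnon-8-enamide | C=CCCCCCCC(=O)N(C)OC
F2 | step 3 | 1-(2,6-dimethoxyphenyl)non-8-en-1-one | COc1cccc(OC)c1C(=O)CCCCCCC=C
F3 | step 3 | 9-[9-(2,6-dimethoxyphenyl)-9-oxononyl]-9-borabicyclo[3.3.1]nonane | COc1cccc(OC)c1C(=O)CCCCCCCCB1C2CCCC1CCC2
F4 | step 3 | 9-(3,4-dimethoxyphenyl)-1-(2,6-dimethoxyphenyl)nonan-1-one | COc1cccc(OC)c1C(=O)CCCCCCCCc1ccc(OC)c(OC)c1
F5 | step 1 | cyclonon-1-en-1-yl trifluoromethanesulfonate (ring-cis double bond) | O=S(=O)(O/C1=C/CCCCCCC1)C(F)(F)F
F6 | step 1 | 1-(2,6-dimethoxyphenyl)cyclonon-1-ene (ring-cis double bond) | COc1cccc(OC)c1/C2=C/CCCCCCC2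
F7 | step 4 | 9-(3,4-dihydroxyphenyl)-1-(2,6-dimethoxyphenyl)nonan-1-one | COc1cccc(OC)c1C(=O)CCCCCCCCc1ccc(O)c(O)c1
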